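The route rests on cutting the azepane ring at C5–C6 and C7–C8 (numbering: N4, C5–C8 the four azepane CH2 groups, C9 the ring-fusion CH), so that the unsubstituted C6–C7 unit is delivered as a two-carbon linchpin between N4–CH2 (C5) and a formyl carbon on C9 (C8). In the key step a photoredox radical–polar crossover (conjunctive olefination) lets the decarboxylatively formed C5 radical add to vinyltriphenylphosphonium bromide, and the resulting ylide closes the seven-membered ring, trans-fused to the cyclopentane, by Wittig reaction. The precursor is an N4-(carboxymethyl) C9-formyl 1-azaspiro[4.4]nonane lactam carrying the hydroxy lactone, built from L-pyroglutamic acid; its C3 lactam carbonyl later accepts the side-chain lactone.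

Key step: step 13

Remark on numbering: atoms carry the locants of the target skeleton: N4, C3, C2, C1, C9a (pyrrolidine); C5–C8 and C9 (azepane); C9a, C9, C10 (CHEt), C11 (CH–O), C12 (cyclopentane); C13 (C(OH)CH3) and C14 (C=O) in the fused lactone; C18–C21 in the side-chain lactone. "Up" is the face of the cyclopentane that carries N4; in the target C8, O11 and C13 are down, ethyl is up.

Assumption: 3-methyl-2-(triisopropylsilyloxy)furan is prepared (step 14) because its commercial supply is uncertain; all other starting materials and reagents are taken as commercial.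

Step 1
Reactants: 1 L-pyroglutamic acid; 2 pivalaldehyde
Product: 3 (2R,5S)-2-tert-butyl-3-oxa-1-azabicyclo[3.3.0]octane-4,8-dione
Conditions: p-TsOH (cat.), toluene, Dean–Stark, reflux
Reagents that add atoms: none
Why: Acid-catalysed N,O-acetalisation of the lactam NH and the carboxylic acid should close the cis-fused bicycle with tert-butyl on the convex face, which stores the chirality of the future C9a (self-regeneration of stereocentres).

Step 2
Reactants: 3 (2R,5S)-2-tert-butyl-3-oxa-1-azabicyclo[3.3.0]octane-4,8-dione; 4 1-bromopent-2-yne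
Product: 5 (2R,5R)-2-tert-butyl-5-(pent-2-yn-1-yl)-3-oxa-1-azabicyclo[3.3.0]octane-4,8-dione
Conditions: LiN(SiMe3)2, THF, −78 °C; then 4, −78 → −30 °C
Reagents that add atoms: none
Why: The bridgehead lactone enolate (more acidic than the lactam α-CH2) should be alkylated by the propargylic bromide on the convex face cis to tert-butyl, so the new C9a–C12 bond replaces H with retention and fixes the quaternary C9a.

Step 3
Reactants: 5 (2R,5R)-2-tert-butyl-5-(pent-2-yn-1-yl)-3-oxa-1-azabicyclo[3.3.0]octane-4,8-dione
Product: 6 (2R,5R)-2-tert-butyl-5-(2-oxopentyl)-3-oxa-1-azabicyclo[3.3.0]octane-4,8-dione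
Conditions: NaAuCl4·2H2O (5 mol %), EtOH/H2O, rt
Reagents that add atoms: water, O
Why: Trivalent-gold-catalysed alkyne hydration should be steered by 5-exo-dig participation of the lactone carbonyl oxygen, which places the new ketone at C11 (γ to the lactone carbonyl).

Step 4
Reactants: 6 (2R,5R)-2-tert-butyl-5-(2-oxopentyl)-3-oxa-1-azabicyclo[3.3.0]octane-4,8-dione
Product: 7 (5R)-7-ethyl-8-hydroxy-1-azaspiro[4.4]non-7-ene-2,6-dione (enol form of the spiro 2,6,8-trione)
Conditions: KOt-Bu (2.2 equiv), THF, 0 °C → rt; then 1 M HCl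
Reagents that add atoms: none
Why: Intramolecular Claisen (Dieckmann-type) acylation of the C10 ketone enolate by the activated lactone carbonyl should close the cyclopentane-1,3-dione (5-exo-trig), and the expelled hemiaminal alkoxide collapses to pivalaldehyde and the free lactam.

Step 5
Reactants: 7 (5R)-7-ethyl-8-hydroxy-1-azaspiro[4.4]non-7-ene-2,6-dione
Product: 8 (5R)-7-ethyl-8-methoxy-1-azaspiro[4.4]non-7-ene-2,6-dione
Conditions: MeOH, p-TsOH (cat.), 3 Å molecular sieves, reflux
Reagents that add atoms: methanol, CO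
Why: Acid-catalysed enol etherification of the cyclic 1,3-dione should take place at the carbonyl remote from the quaternary spiro carbon (C11), leaving the hindered C9 carbonyl as the vinylogous ester C=O.

Step 6
Reactants: 8 (5R)-7-ethyl-8-methoxy-1-azaspiro[4.4]non-7-ene-2,6-dione; 9 tert-butyl bromoacetate
Product: 10 tert-butyl 2-[(5R)-7-ethyl-8-methoxy-2,6-dioxo-1-azaspiro[4.4]non-7-en-1-yl]acetate
Conditions: NaH, DMF, 0 °C → rt
Reagents that add atoms: none
Why: N-alkylation of the lactam anion (the most acidic site) installs C5 together with a carboxyl group that is later lost as CO2, and gives nitrogen a substituent that shields the upper face of the five-membered carbocycle.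

Step 7
Reactants: 10 tert-butyl 2-[(5R)-7-ethyl-8-methoxy-2,6-dioxo-1-azaspiro[4.4]non-7-en-1-yl]acetate
Product: 12 tert-butyl 2-[(5R)-7-ethyl-2,8-dioxo-1-azaspiro[4.4]non-6-en-1-yl]acetate, via allylic alcohol 11 (not isolated)
Conditions: NaBH4, CeCl3·7H2O, MeOH, 0 °C → rt; then 1 M HCl, THF, rt
Reagents that add atoms: none
Why: Luche 1,2-reduction of the vinylogous ester carbonyl followed by acid hydrolysis (Stork–Danheiser transposition) should move the enone so that C11 is the ketone and C9 the unsubstituted β-carbon, while the tert-butyl ester and the lactam are inert.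

Step 8
Reactants: 12 tert-butyl 2-[(5R)-7-ethyl-2,8-dioxo-1-azaspiro[4.4]non-6-en-1-yl]acetate
Product: 14 tert-butyl 2-[(5R,6R,7R)-6-ethenyl-7-ethyl-2,8-dioxo-1-azaspiro[4.4]nonan-1-yl]acetate, via silyl enol ether 13 (not isolated)
Conditions: CH2=CHMgBr, CuBr·SMe2 (20 mol %), Me3SiCl, THF, −78 → −40 °C; then 1 M HCl, THF; DBU (cat.), CH2Cl2, rt
Reagents that add atoms: vinylmagnesium bromide, C=C[Mg]Br; chlorotrimethylsilane, C[Si](C)(C)Cl
Why: Copper-catalysed conjugate addition of the vinyl group (a masked C8 aldehyde) should occur at C9 on the face opposite to the N-CH2CO2t-Bu arm of the adjacent spiro carbon, and hydrolysis with base equilibration places the C10 ethyl group trans to vinyl.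

Step 9
Reactants: 14 tert-butyl 2-[(5R,6R,7R)-6-ethenyl-7-ethyl-2,8-dioxo-1-azaspiro[4.4]nonan-1-yl]acetate; 15 ethyl (2S)-2-(trifluoromethylsulfonyloxy)propanoate
Product: 16 tert-butyl 2-[(5S,6R,7R,9R)-6-ethenyl-9-[(2S)-1-ethoxy-1-oxopropan-2-yl]-7-ethyl-2,8-dioxo-1-azaspiro[4.4]nonan-1-yl]acetate
Conditions: LiN(SiMe3)2 (1.05 equiv), THF, −78 °C; then 15, −78 → −40 °C
Reagents that add atoms: none
Why: Kinetic deprotonation at the C12 methylene (not the tertiary C10–H or the less acidic glycinate CH2) and SN2 alkylation by the lactate triflate with inversion should form C12–C13 anti to the N substituent; the C13 configuration is of no consequence because C13 is enolised in step 11.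

Step 10
Reactants: 16 tert-butyl 2-[(5S,6R,7R,9R)-6-ethenyl-9-[(2S)-1-ethoxy-1-oxopropan-2-yl]-7-ethyl-2,8-dioxo-1-azaspiro[4.4]nonan-1-yl]acetate
Product: 18 lactone acid (N4-CH2CO2H spiro-lactam; C9 vinyl down, C10 ethyl up, cis-fused γ-lactone O–C11/C12–C13 down, C13 methyl exo), via lactone tert-butyl ester 17 (not isolated)
Conditions: LiBH(s-Bu)3, THF, −78 → 0 °C; then CF3CO2H, CH2Cl2, rt
Reagents that add atoms: none
Why: The bulky hydride should attack the C11 ketone anti to the branched C12 side chain (syn to the smaller ethyl group) and the alkoxide cis to C13 closes the γ-lactone on the ethyl ester; trifluoroacetic acid then completes lactonisation and cleaves the tert-butyl ester, so that the C5 hydrogens (now α to a carboxylate) are not acidic in step 11.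

Step 11
Reactants: 18 lactone acid
Product: 19 hydroxy lactone acid (as 18, with C13 bearing OH exo and CH3 endo)
Conditions: KN(SiMe3)2 (2.2 equiv), THF, −78 °C; then 2-(phenylsulfonyl)-3-phenyloxaziridine, −78 °C; 1 M HCl
Reagents that add atoms: 2-(phenylsulfonyl)-3-phenyloxaziridine, O=S(=O)(N1OC1c1ccccc1)c1ccccc1
Why: Enolate oxidation with the Davis oxaziridine: the carboxylate/lactone-enolate dianion should be hydroxylated at C13 from the convex face of the cis-fused bicyclic lactone, which puts OH cis to the ring-fusion hydrogens and methyl on the concave face.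

Step 12
Reactants: 19 hydroxy lactone acid
Product: 20 formyl hydroxy lactone acid (as 19, with CHO in place of vinyl on C9)
Conditions: O3, CH2Cl2/MeOH, −78 °C; then Me2S, −78 °C → rt
Reagents that add atoms: ozone, [O-][O+]=O
Why: Ozonolysis with reductive work-up cleaves only the vinyl group and unveils the C8 aldehyde, whose C9 configuration (trans to the C10 ethyl group and to N4) should also be the thermodynamically preferred one.

Step 13
Reactants: 20 formyl hydroxy lactone acid; 21 vinyltriphenylphosphonium bromide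
Product: 23 azepine lactam (3-oxo-7,8-didehydro tetracycle: pyrrolidinone, Z-azepine trans-fused to the cyclopentane, hydroxy lactone), via phosphonium ylide 22 (not isolated)
Conditions: 4CzIPN (5 mol %), Cs2CO3 (1.5 equiv), 21 (1.5 equiv), MeCN (0.01 M), blue LEDs (450 nm), rt
Reagents that add atoms: none
Why: The excited photocatalyst oxidises the caesium carboxylate of 20, loss of CO2 gives the nucleophilic N4–CH2 (C5) α-amido radical, this adds to the terminal carbon of the vinylphosphonium salt (C5–C6), and reduction of the α-phosphonio radical by the reduced photocatalyst gives ylide 22, which olefinates the C9 formyl group (C7=C8). The closest known reaction type is the three-component photoredox conjunctive olefination of a carboxylic acid, a vinylphosphonium salt and an aldehyde, run here as a ring closure because acid and aldehyde are in one molecule. The azepine ring closes by 7-exo-trig attack of the ylide carbon C7 on the formyl carbon C8 followed by oxaphosphetane collapse, and the ring size enforces the Z alkene. No stereocentre is created: C9 keeps the configuration set in step 8 (formyl anti to N4), so the new ring is trans-fused to the cyclopentane. The step needs addition of the radical to the acceptor to outrun abstraction of the formyl hydrogen, and intramolecular Wittig closure to outrun protonation or intermolecular olefination of 22; the excess of the strongly electron-poor acceptor, the aprotic carbonate medium and high dilution should secure this.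

Step 14
Reactants: 24 3-methylfuran-2(5H)-one
Product: 25 3-methyl-2-(triisopropylsilyloxy)furan
Conditions: i-Pr3SiOTf, Et3N, CH2Cl2, 0 °C
Reagents that add atoms: triisopropylsilyl trifluoromethanesulfonate, CC(C)[Si](OS(=O)(=O)C(F)(F)F)(C(C)C)C(C)C
Why: Soft enolisation and O-silylation of the butenolide give the aromatic 2-silyloxyfuran, the nucleophile of the vinylogous Mannich reaction.

Step 15
Reactants: 23 azepine lactam; 25 3-methyl-2-(triisopropylsilyloxy)furan
Product: 27 butenolide adduct (as 23, with C3 bearing H and the (2S)-4-methyl-5-oxo-2,5-dihydrofuran-2-yl group; C3 S, C18 S), via N,O-silyl acetal 26 (not isolated)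
Conditions: IrCl(CO)(PPh3)2 (1 mol %), (Me2HSi)2O, toluene, rt; then 25, Me3SiOTf (0.2 equiv), CH2Cl2, −78 → 0 °C; aqueous citric acid work-up
Reagents that add atoms: 1,1,3,3-tetramethyldisiloxane, C[SiH](C)O[SiH](C)C
Why: Iridium-catalysed hydrosilylation should reduce only the tertiary lactam (lactones untouched) to the N,O-silyl acetal, whose iminium ion is attacked at C3 by the silyloxyfuran (reductive vinylogous Mukaiyama–Mannich reaction) on the face opposite to the azepine ring (trans to C9, cis to C12) through the open transition state that gives the threo C3/C18 relationship.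

Step 16
Reactants: 27 butenolide adduct
Product: 28 CNP0260919.2 (target)
Conditions: H2 (1–4 atm), Rh/C, EtOAc, rt
Reagents that add atoms: none
Why: Heterogeneous hydrogenation should saturate the C7=C8 bond and add hydrogen to the butenolide from the face opposite to the C18 substituent, which sets the C20 methyl group cis to the pyrrolidine substituent.

Compound list
1 | L-pyroglutamic acid, (2S)-5-oxopyrrolidine-2-carboxylic acid | OC(=O)[C@@H]1CCC(=O)N1 | starting material
2 | pivalaldehyde | CC(C)(C)C=O | starting material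
3 | (2R,5S)-2-tert-butyl-3-oxa-1-azabicyclo[3.3.0]octane-4,8-dione | CC(C)(C)[C@H]1OC(=O)[C@@H]2CCC(=O)N12 | intermediate
4 | 1-bromopent-2-yne | CCC#CCBr | starting material
5 | (2R,5R)-2-tert-butyl-5-(pent-2-yn-1-yl)-3-oxa-1-azabicyclo[3.3.0]octane-4,8-dione | CC(C)(C)[C@H]1OC(=O)[C@]2(CC#CCC)CCC(=O)N12 | intermediate
6 | (2R,5R)-2-tert-butyl-5-(2-oxopentyl)-3-oxa-1-azabicyclo[3.3.0]octane-4,8-dione | CC(C)(C)[C@H]1OC(=O)[C@]2(CC(=O)CCC)CCC(=O)N12 | intermediate
7 | (5R)-7-ethyl-8-hydroxy-1-azaspiro[4.4]non-7-ene-2,6-dione (enol of the trione) | O=C1CC[C@]2(N1)C(=O)C(CC)=C(O)C2 | intermediate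
8 | (5R)-7-ethyl-8-methoxy-1-azaspiro[4.4]non-7-ene-2,6-dione | O=C1CC[C@]2(N1)C(=O)C(CC)=C(OC)C2 | intermediate
9 | tert-butyl bromoacetate | BrCC(=O)OC(C)(C)C | starting material
10 | tert-butyl 2-[(5R)-7-ethyl-8-methoxy-2,6-dioxo-1-azaspiro[4.4]non-7-en-1-yl]acetate | O=C1CC[C@]2(N1CC(=O)OC(C)(C)C)C(=O)C(CC)=C(OC)C2 | intermediate
11 | tert-butyl 2-[(5R)-7-ethyl-6-hydroxy-8-methoxy-2-oxo-1-azaspiro[4.4]non-7-en-1-yl]acetate (both C6 epimers; not isolated) | O=C1CC[C@]2(N1CC(=O)OC(C)(C)C)C(O)C(CC)=C(OC)C2 | intermediate
12 | tert-butyl 2-[(5R)-7-ethyl-2,8-dioxo-1-azaspiro[4.4]non-6-en-1-yl]acetate | O=C1CC[C@]2(N1CC(=O)OC(C)(C)C)C=C(CC)C(=O)C2 | intermediate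
13 | tert-butyl 2-[(5R,6R)-6-ethenyl-7-ethyl-2-oxo-8-(trimethylsilyloxy)-1-azaspiro[4.4]non-7-en-1-yl]acetate (not isolated) | O=C1CC[C@]2(N1CC(=O)OC(C)(C)C)[C@H](C=C)C(CC)=C(O[Si](C)(C)C)C2 | intermediate
14 | tert-butyl 2-[(5R,6R,7R)-6-ethenyl-7-ethyl-2,8-dioxo-1-azaspiro[4.4]nonan-1-yl]acetate | O=C1CC[C@]2(N1CC(=O)OC(C)(C)C)[C@H](C=C)[C@@H](CC)C(=O)C2 | intermediate
15 | ethyl (2S)-2-(trifluoromethylsulfonyloxy)propanoate | C[C@H](OS(=O)(=O)C(F)(F)F)C(=O)OCC | starting material
16 | tert-butyl 2-[(5S,6R,7R,9R)-6-ethenyl-9-[(2S)-1-ethoxy-1-oxopropan-2-yl]-7-ethyl-2,8-dioxo-1-azaspiro[4.4]nonan-1-yl]acetate | O=C1CC[C@]2(N1CC(=O)OC(C)(C)C)[C@H](C=C)[C@@H](CC)C(=O)[C@@H]2[C@H](C)C(=O)OCC | intermediate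
17 | lactone tert-butyl ester: tert-butyl ester of 18 (not isolated) | O=C1CC[C@]2(N1CC(=O)OC(C)(C)C)[C@H](C=C)[C@@H](CC)[C@@H]3OC(=O)[C@@H](C)[C@H]23 | intermediate
18 | lactone acid: N4-(carboxymethyl) 3-oxo spiro-lactam; cyclopentane with C9 vinyl (down), C10 ethyl (up), γ-lactone cis-fused at C11–O/C12–C13 (down), C13-H with CH3 exo (C9a S, C9 R, C10 R, C11 S, C12 R, C13 S) | O=C1CC[C@]2(N1CC(=O)O)[C@H](C=C)[C@@H](CC)[C@@H]3OC(=O)[C@@H](C)[C@H]23 | intermediate
19 | hydroxy lactone acid: as 18 with C13(OH)(CH3), OH exo (C13 S) | O=C1CC[C@]2(N1CC(=O)O)[C@H](C=C)[C@@H](CC)[C@@H]3OC(=O)[C@@](C)(O)[C@H]23 | intermediate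
20 | formyl hydroxy lactone acid: as 19 with C9–CHO (down) in place of vinyl | O=C1CC[C@]2(N1CC(=O)O)[C@H](C=O)[C@@H](CC)[C@@H]3OC(=O)[C@@](C)(O)[C@H]23 | intermediate
21 | vinyltriphenylphosphonium bromide | C=C[P+](c1ccccc1)(c1ccccc1)c1ccccc1.[Br-] | starting material
22 | phosphonium ylide: as 20 with N4–CH2CH2CH=PPh3 in place of N4–CH2CO2H (not isolated) | O=C1CC[C@]2(N1CCC=P(c1ccccc1)(c1ccccc1)c1ccccc1)[C@H](C=O)[C@@H](CC)[C@@H]3OC(=O)[C@@](C)(O)[C@H]23 | intermediate
23 | azepine lactam: target skeleton with C3=O (no side chain) and a Z C7=C8 double bond (C9a S, C9 R, C10 R, C11 S, C12 R, C13 S) | CC[C@H]1[C@@H]2OC(=O)[C@@](C)(O)[C@@H]2[C@@]23CCC(=O)N2CCC=C[C@H]13 | intermediate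
24 | 3-methylfuran-2(5H)-one | CC1=CCOC1=O | starting material
25 | 3-methyl-2-(triisopropylsilyloxy)furan | Cc1ccoc1O[Si](C(C)C)(C(C)C)C(C)C | intermediate
26 | N,O-silyl acetal: as 23 with C3(H)–O–SiMe2–O–SiMe2H in place of C3=O (C3 epimers; not isolated) | CC[C@H]1[C@@H]2OC(=O)[C@@](C)(O)[C@@H]2[C@@]23CCC(O[Si](C)(C)O[SiH](C)C)N2CCC=C[C@H]13 | intermediate
27 | butenolide adduct: as 23 with C3 (S) bearing H and the (2S)-4-methyl-5-oxo-2,5-dihydrofuran-2-yl group | CC[C@H]1[C@@H]2OC(=O)[C@@](C)(O)[C@@H]2[C@@]23CC[C@@H]([C@@H]4C=C(C)C(=O)O4)N2CCC=C[C@H]13 | intermediate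
28 | CNP0260919.2 | CC[C@H]1[C@@H]2OC(=O)[C@@](C)(O)[C@@H]2[C@@]23CC[C@@H]([C@@H]4C[C@H](C)C(=O)O4)N2CCCC[C@H]13 | target

Total step count: 16. Longest linear sequence: 15 steps (steps 1–13, 15 and 16; step 14 is a one-step side branch).

Steps most likely to fail

Step 13. What may go wrong: the ylide is protonated before it reaches the formyl group, the C5 radical abstracts the formyl hydrogen, or Wittig reaction between molecules gives oligomers, so that the ring does not close. Fallback: the route sets out from 19 (before ozonolysis). Photoredox decarboxylative radical allylation of 19 with allyl phenyl sulfone (4CzIPN, Cs2CO3, MeCN, blue LEDs) should give the N4-(but-3-en-1-yl) vinyl lactam F1, in which C5–C6 is formed by radical addition and loss of the sulfonyl radical. Ring-closing metathesis of F1 with the second-generation Grubbs catalyst RuCl2(=CHPh)(PCy3)(H2IMes) in CH2Cl2 at 40 °C then forms C7=C8 with loss of ethene and comes back to the route at 23; step 12 is not needed on this path.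

Step 10. What may go wrong: poor facial selectivity of hydride delivery at C11; attack from the face of the C12 side chain gives the alcohol that cannot lactonise. Fallback: the route sets out from 16. Reduction with NaBH4 and CeCl3·7H2O in MeOH should give the C11-epimeric hydroxy diester F2 (hydroxyl up, cis to ethyl). Selective saponification of its ethyl ester (LiOH, THF/H2O, 0 °C) gives the hydroxy acid F3, and Mitsunobu lactonisation (PPh3, DIAD, THF) closes the γ-lactone with inversion at C11 to give 17. Trifluoroacetic acid then leads back to the route at 18.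

Step 9. What may go wrong: slow SN2 displacement at the secondary triflate by the hindered enolate next to the spiro centre, with O-alkylation or elimination of the triflate taking over. Fallback: the route sets out from 14. Alkylation of its C12 lithium enolate with the primary electrophile ethyl iodoacetate (LiN(SiMe3)2, THF, −78 °C) should give the keto diester F4. Reduction with LiBH(s-Bu)3 and treatment with CF3CO2H as in step 10 give, through the nor-methyl lactone tert-butyl ester F5, the nor-methyl lactone acid F6. Methylation of its dianion (LiN(i-Pr)2, 2.2 equiv, then MeI, THF, −78 °C) on the convex face installs the C13 methyl group and comes back to the route at 18.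

Further compounds
F1 | step 13 | N4-(but-3-en-1-yl) vinyl lactam: as 19 with N4–CH2CH2CH=CH2 in place of N4–CH2CO2H | O=C1CC[C@]2(N1CCC=C)[C@H](C=C)[C@@H](CC)[C@@H]3OC(=O)[C@@](C)(O)[C@H]23
F2 | step 10 | C11-epimeric hydroxy diester: as 16 with C11 H(OH), hydroxyl up | O=C1CC[C@]2(N1CC(=O)OC(C)(C)C)[C@H](C=C)[C@@H](CC)[C@@H](O)[C@@H]2[C@H](C)C(=O)OCC
F3 | step 10 | hydroxy acid: as F2 with the ethyl ester hydrolysed | O=C1CC[C@]2(N1CC(=O)OC(C)(C)C)[C@H](C=C)[C@@H](CC)[C@@H](O)[C@@H]2[C@H](C)C(=O)O
F4 | step 9 | keto diester: as 16 with CH2CO2Et on C12 (no C13 methyl) | O=C1CC[C@]2(N1CC(=O)OC(C)(C)C)[C@H](C=C)[C@@H](CC)C(=O)[C@@H]2CC(=O)OCC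
F5 | step 9 | nor-methyl lactone tert-butyl ester: as 17 with C13H2 | O=C1CC[C@]2(N1CC(=O)OC(C)(C)C)[C@H](C=C)[C@@H](CC)[C@@H]3OC(=O)C[C@H]23
F6 | step 9 | nor-methyl lactone acid: as 18 with C13H2 | O=C1CC[C@]2(N1CC(=O)O)[C@H](C=C)[C@@H](CC)[C@@H]3OC(=O)C[C@H]23
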